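**Retrosynthetic overview**
1. Last bond: the aryl–O–CH2 ether, made by Mitsunobu coupling of purchased isofraxidin with the primary allylic alcohol of the monocyclic sesquiterpene diol; the coumarin ring is never built.
2. Ring locants used below: C-1 carbinol, C-2 CMe2, C-3 CH carrying the side chain, C-4 C=CH2, C-5 and C-6 CH2. At the ketone level (C-1 = C=O) the exocyclic C-4 methylidene is γ,δ to the carbonyl along both arcs of the ring (C-1/C-2/C-3/C-4 and C-1/C-6/C-5/C-4), so two Claisen retrons share one carbonyl and one alkene.
3. Key disconnection: both ring bonds C-2–C-3 and C-5–C-6 in one operation, back to the 1,3-dioxane ketal of 3-methylbutan-2-one with a 2-alkylidenepropane-1,3-diol (double [3,3] cascade). Ring order: temporary 1,3-dioxane (step 1), then the carbocycle (step 6).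
4. The alkylidene dioxane comes from cross-metathesis of the 5-methylidene-1,3-dioxane ketal with a terminal alkene cut from geranyl acetate, which also supplies the E side-chain alkene unchanged.
5. Configuration: the key step gives the ketone as a racemate at C-3; C-1 is set by catalyst-controlled (CBS) reduction, which at the same time sorts the two C-3 antipodes into separable cis and trans alcohols, so C-3 is fixed by separation, not by induction.

Key step: step 6

Remark: isofraxidin (7-hydroxy-6,8-dimethoxycoumarin), geranyl acetate, 2-methylidenepropane-1,3-diol and 3-methylbutan-2-one are taken as purchased compounds.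

Step 1
Reactants: 1 2-methylidenepropane-1,3-diol; 2 3-methylbutan-2-one
Product: 3 2-methyl-5-methylidene-2-(propan-2-yl)-1,3-dioxane
Conditions: TsOH·H2O (1 mol %), cyclohexane, reflux, Dean–Stark trap
Reagents that add atoms: none
Why: Acid-catalysed ketalisation of a ketone with a 1,3-diol under azeotropic removal of water should give the six-membered dioxane, and no stereocentre is formed.

Step 2
Reactants: 4 geranyl acetate [(2E)-3,7-dimethylocta-2,6-dien-1-yl acetate]
Product: 5 (2E)-5-(3,3-dimethyloxiran-2-yl)-3-methylpent-2-en-1-yl acetate (racemic)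
Conditions: mCPBA (1.05 equiv), CH2Cl2, 0 °C
Reagents that add atoms: 3-chloroperoxybenzoic acid (mCPBA), OOC(=O)c1cccc(Cl)c1
Why: Prilezhaev epoxidation should take the electron-rich terminal trisubstituted alkene because the 2,3-alkene is deactivated by the allylic acetoxy group, and the racemic epoxide stereocentre is destroyed in step 3.

Step 3
Reactants: 5 (2E)-5-(3,3-dimethyloxiran-2-yl)-3-methylpent-2-en-1-yl acetate
Product: 6 (2E)-3-methyl-6-oxohex-2-en-1-yl acetate
Conditions: H5IO6 (1.1 equiv), THF/H2O, 0 °C → rt
Reagents that add atoms: none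
Why: Periodic acid should open the epoxide to the diol and cleave it in the same flask (glycol cleavage), the standard degradation of 6,7-epoxygeranyl esters to the C-6 aldehyde.

Step 4
Reactants: 6 (2E)-3-methyl-6-oxohex-2-en-1-yl acetate
Product: 7 (2E)-3-methylhepta-2,6-dien-1-yl acetate
Conditions: Ph3PCH3Br, KN(SiMe3)2, THF, 0 °C; then 6, −78 → 0 °C
Reagents that add atoms: methyltriphenylphosphonium bromide, C[P+](c1ccccc1)(c1ccccc1)c1ccccc1.[Br-]
Why: Wittig methylenation of an unhindered aldehyde by the preformed ylide at low temperature should be much faster than attack on the acetate, and no stereocentre is involved.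

Step 5
Reactants: 7 (2E)-3-methylhepta-2,6-dien-1-yl acetate; 3 2-methyl-5-methylidene-2-(propan-2-yl)-1,3-dioxane
Product: 8 (2E)-3-methyl-6-[2-methyl-2-(propan-2-yl)-1,3-dioxan-5-ylidene]hex-2-en-1-yl acetate
Conditions: second-generation Hoveyda–Grubbs catalyst (5 mol %), 3 (4 equiv), CH2Cl2, 40 °C
Reagents that add atoms: none
Why: Olefin cross-metathesis of a terminal alkene with an excess of a 1,1-disubstituted alkene that does not homodimerise should give the trisubstituted alkylidene, with no E/Z question because the two allylic arms of 3 are identical and with the trisubstituted 2,3-alkene left untouched.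

Step 6
Reactants: 8 (2E)-3-methyl-6-[2-methyl-2-(propan-2-yl)-1,3-dioxan-5-ylidene]hex-2-en-1-yl acetate
Product: 12 (2E)-5-(2,2-dimethyl-6-methylidene-3-oxocyclohexyl)-3-methylpent-2-en-1-yl acetate (racemic), via hydroxy enol ether 9 (not isolated), via hydroxy ketone 10 (not isolated), via dimethylideneoxane 11 (not isolated)
Conditions: 2,4-dinitrophenol (10 mol %), 4 Å molecular sieves, mesitylene, 150 °C, then 200 °C (sealed tube)
Reagents that add atoms: none
Why: Proposed new method: the acid opens the dioxane of 8 and the oxocarbenium ion loses a proton from the isopropyl side to give the tetrasubstituted enol ether 9 (the thermodynamically favoured one, through which ketals of unsymmetrical methyl ketones are expected to rearrange), and 9 undergoes a chair-like [3,3] shift that bonds the former isopropyl carbon to C-3 and turns the CH2–O carbon of the migrating arm into a terminal methylidene in 10; the closest known reaction type is the ketal Claisen rearrangement of allylic alcohols. The hydroxymethyl arm left in 10 then adds to the methyl ketone and loses water to the exocyclic enol ether 11, the only enol ether possible because the other alpha carbon is quaternary. 11 is an allyl vinyl ether whose two methylidene ends are held across one oxane ring, and a second [3,3] shift through a boat-like transition state, of the type known as the Claisen ring contraction of 2-methylidene tetrahydropyrans, bonds the enol-ether CH2 to the methylidene made in the first shift (C-5–C-6), makes the remaining CH2–O arm the final exocyclic methylidene and releases the C-1 ketone; an acid-assisted ion-pair path would end in the same product because both ends of the 2-substituted allyl unit are CH2 groups. The cyclohexanone ring is therefore closed in the second shift, as a sigmatropic contraction of the six-membered oxane to the six-membered carbocycle. The one new stereocentre, C-3, arises in the first shift from the achiral ether 9 and is racemic, so its absolute configuration is left to step 7. The selectivity required is enolisation toward the isopropyl group before the first shift, relied on from the greater stability of the more substituted enol ether, and toward the methyl group before the second, which the quaternary C-2 enforces.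

Step 7
Reactants: 12 (2E)-5-(2,2-dimethyl-6-methylidene-3-oxocyclohexyl)-3-methylpent-2-en-1-yl acetate (racemic)
Product: 13 (2E)-5-[(1S,3R)-3-hydroxy-2,2-dimethyl-6-methylidenecyclohexyl]-3-methylpent-2-en-1-yl acetate
Conditions: (S)-2-methyl-CBS-oxazaborolidine (0.3 equiv), catecholborane (1.5 equiv), toluene, −78 → −40 °C; MeOH quench; chromatographic removal of the trans diastereomer
Reagents that add atoms: none
Why: Corey–Bakshi–Shibata reduction, in which the oxazaborolidine should tell the quaternary C-2 from the C-6 methylene and deliver hydride to the same face of C-1 in both antipodes of 12, sets C-1 as R and turns the (3S) antipode into the cis alcohol 13 while the (3R) antipode ends as the trans diastereomer that is separated, so the configuration at C-3 is fixed here by diastereomer separation.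

Step 8
Reactants: 13 (2E)-5-[(1S,3R)-3-hydroxy-2,2-dimethyl-6-methylidenecyclohexyl]-3-methylpent-2-en-1-yl acetate
Product: 14 (1R,3S)-3-[(3E)-5-hydroxy-3-methylpent-3-en-1-yl]-2,2-dimethyl-4-methylidenecyclohexan-1-ol
Conditions: K2CO3 (0.2 equiv), MeOH, 0 °C → rt
Reagents that add atoms: none
Why: Base-catalysed transesterification with methanol should remove the primary acetate without touching the alkenes or either stereocentre.

Step 9
Reactants: 14 (1R,3S)-3-[(3E)-5-hydroxy-3-methylpent-3-en-1-yl]-2,2-dimethyl-4-methylidenecyclohexan-1-ol; 15 isofraxidin (7-hydroxy-6,8-dimethoxy-2H-chromen-2-one)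
Product: 16 7-{[(2E)-5-[(1S,3R)-3-hydroxy-2,2-dimethyl-6-methylidenecyclohexyl]-3-methylpent-2-en-1-yl]oxy}-6,8-dimethoxy-2H-chromen-2-one (CNP0306576.1)
Conditions: PPh3, diisopropyl azodicarboxylate, THF, 0 °C → rt
Reagents that add atoms: none
Why: In the Mitsunobu etherification the acidic phenol of 15 should displace the activated primary allylic alcohol by SN2 with the E geometry kept, while the hindered secondary alcohol next to the quaternary carbon does not react and no stereocentre is touched.

**Compound list**
1 | 2-methylidenepropane-1,3-diol | C=C(CO)CO | starting material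
2 | 3-methylbutan-2-one | CC(=O)C(C)C | starting material
3 | 2-methyl-5-methylidene-2-(propan-2-yl)-1,3-dioxane | C=C1COC(C)(C(C)C)OC1 | intermediate
4 | geranyl acetate, (2E)-3,7-dimethylocta-2,6-dien-1-yl acetate | CC(C)=CCC/C(C)=C/COC(C)=O | starting material
5 | (2E)-5-(3,3-dimethyloxiran-2-yl)-3-methylpent-2-en-1-yl acetate (racemic) | CC1(C)OC1CC/C(C)=C/COC(C)=O | intermediate
6 | (2E)-3-methyl-6-oxohex-2-en-1-yl acetate | O=CCC/C(C)=C/COC(C)=O | intermediate
7 | (2E)-3-methylhepta-2,6-dien-1-yl acetate | C=CCC/C(C)=C/COC(C)=O | intermediate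
8 | (2E)-3-methyl-6-[2-methyl-2-(propan-2-yl)-1,3-dioxan-5-ylidene]hex-2-en-1-yl acetate (racemic) | CC(C)C1(C)OCC(=CCC/C(C)=C/COC(C)=O)CO1 | intermediate
9 | (2E)-7-(hydroxymethyl)-3-methyl-8-[(3-methylbut-2-en-2-yl)oxy]octa-2,6-dien-1-yl acetate (6E/6Z mixture) | CC(C)=C(C)OCC(CO)=CCC/C(C)=C/COC(C)=O | intermediate (not isolated)
10 | (2E)-6-(3-hydroxyprop-1-en-2-yl)-3,7,7-trimethyl-8-oxonon-2-en-1-yl acetate (racemic) | CC(=O)C(C)(C)C(CC/C(C)=C/COC(C)=O)C(=C)CO | intermediate (not isolated)
11 | (2E)-5-(3,3-dimethyl-2,5-dimethylideneoxan-4-yl)-3-methylpent-2-en-1-yl acetate (racemic) | C=C1OCC(=C)C(CC/C(C)=C/COC(C)=O)C1(C)C | intermediate (not isolated)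
12 | (2E)-5-(2,2-dimethyl-6-methylidene-3-oxocyclohexyl)-3-methylpent-2-en-1-yl acetate (racemic) | C=C1CCC(=O)C(C)(C)C1CC/C(C)=C/COC(C)=O | intermediate
13 | (2E)-5-[(1S,3R)-3-hydroxy-2,2-dimethyl-6-methylidenecyclohexyl]-3-methylpent-2-en-1-yl acetate | C=C1CC[C@@H](O)C(C)(C)[C@H]1CC/C(C)=C/COC(C)=O | intermediate
14 | (1R,3S)-3-[(3E)-5-hydroxy-3-methylpent-3-en-1-yl]-2,2-dimethyl-4-methylidenecyclohexan-1-ol | C=C1CC[C@@H](O)C(C)(C)[C@H]1CC/C(C)=C/CO | intermediate
15 | isofraxidin, 7-hydroxy-6,8-dimethoxy-2H-chromen-2-one | COc1cc2ccc(=O)oc2c(OC)c1O | starting material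
16 | 7-{[(2E)-5-[(1S,3R)-3-hydroxy-2,2-dimethyl-6-methylidenecyclohexyl]-3-methylpent-2-en-1-yl]oxy}-6,8-dimethoxy-2H-chromen-2-one | C=C1CC[C@@H](O)C(C)(C)[C@H]1CC/C(C)=C/COc1c(OC)cc2ccc(=O)oc2c1OC | target

Total step count: 9.
Longest linear sequence: 8 steps (4 → 16, steps 2 to 9); step 1 is a one-step branch.

**Steps most likely to fail**

Step 6 (Proposed new method). What may go wrong: the opened ketal may enolise toward the methyl group before the first shift, which would move the side chain to the other ring position. The second, boat-type shift may stall at the hydroxy ketone stage. The allylic acetate may migrate at the temperature needed. The fallback uses only known reaction types, sets out from aldehyde 6, comes back to the route at diol 14 (it replaces steps 4 to 8), and forms the two ring bonds in separate steps with full control of both stereocentres. Nozaki–Hiyama–Kishi coupling of 6 with (2-bromoprop-2-en-1-yl)trimethylsilane (CrCl2, NiCl2 cat., DMF) should give the allylic alcohol (2E)-6-hydroxy-3-methyl-7-[(trimethylsilyl)methyl]octa-2,7-dien-1-yl acetate F1. Ketal Claisen rearrangement of the Johnson type with 3-chloro-2,2-dimethoxy-3-methylbutane (2,4-dinitrophenol cat., toluene, 110 °C), whose ketal can enolise only toward its methyl group, should form the C-5–C-6 bond. It should give the chloro ketone (2E,6Z)-11-chloro-3,11-dimethyl-10-oxo-7-[(trimethylsilyl)methyl]dodeca-2,6-dien-1-yl acetate F2, with the side chain trans to the new chain through the chair transition state. CBS reduction ((S)-2-methyl-CBS-oxazaborolidine, catecholborane, toluene, −78 °C) should give the chlorohydrin (2E,6Z,10R)-11-chloro-10-hydroxy-3,11-dimethyl-7-[(trimethylsilyl)methyl]dodeca-2,6-dien-1-yl acetate F3. K2CO3 in MeOH should close the epoxide and remove the acetate to give (2E,6Z)-9-[(2R)-3,3-dimethyloxiran-2-yl]-3-methyl-7-[(trimethylsilyl)methyl]nona-2,6-dien-1-ol F4. BF3·OEt2 in CH2Cl2 at −78 °C should then effect the epoxide-initiated, allylsilane-terminated cyclisation through a chair transition state. This forms the C-2–C-3 bond, places hydroxyl and side chain both equatorial (cis), ends in the exocyclic methylidene, and gives 14.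

Step 7. What may go wrong: in the (3R) antipode the catalyst preference and the ring's own preference for axial hydride attack oppose each other. Facial control may then be incomplete, and the cis fraction would be contaminated by the enantiomer of 13. The fallback sets out from 12 and comes back at 14, replacing catalyst control by a classical resolution. NaBH4 (MeOH, −20 °C) should reduce 12 under substrate control to the racemic cis alcohol rac-(2E)-5-[(1S,3R)-3-hydroxy-2,2-dimethyl-6-methylidenecyclohexyl]-3-methylpent-2-en-1-yl acetate F5. Esterification with (S)-methoxy(phenyl)acetic acid (DCC, DMAP, CH2Cl2) should give two diastereomeric esters that are separated by chromatography; the wanted one is (1R,3S)-3-[(3E)-5-(acetyloxy)-3-methylpent-3-en-1-yl]-2,2-dimethyl-4-methylidenecyclohexyl (2S)-methoxy(phenyl)acetate F6. K2CO3 in MeOH should cleave both ester groups of F6 and give 14.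

Step 5. What may go wrong: the hindered 1,1-disubstituted alkene 3 may turn over slowly, so that self-metathesis of 7 and catalyst decay take over. The fallback sets out from 6 and comes back at 8, using carbonyl olefination in place of metathesis. NaBH4 (MeOH, 0 °C) should give (2E)-6-hydroxy-3-methylhex-2-en-1-yl acetate F7. I2, PPh3 and imidazole (CH2Cl2) should give (2E)-6-iodo-3-methylhex-2-en-1-yl acetate F8. PPh3 in MeCN at reflux should give [(4E)-6-(acetyloxy)-4-methylhex-4-en-1-yl]triphenylphosphonium iodide F9. The ylide (KN(SiMe3)2, THF, −78 °C) should react with purchased 2,2-dimethyl-1,3-dioxan-5-one in a Wittig reaction to give (2E)-6-(2,2-dimethyl-1,3-dioxan-5-ylidene)-3-methylhex-2-en-1-yl acetate F10. Acid-catalysed ketal exchange with an excess of ketone 2 (TsOH cat., removal of acetone by distillation) should give 8.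

**Further compounds**
F1 | step 6 | (2E)-6-hydroxy-3-methyl-7-[(trimethylsilyl)methyl]octa-2,7-dien-1-yl acetate (racemic) | C=C(C[Si](C)(C)C)C(O)CC/C(C)=C/COC(C)=O
F2 | step 6 | (2E,6Z)-11-chloro-3,11-dimethyl-10-oxo-7-[(trimethylsilyl)methyl]dodeca-2,6-dien-1-yl acetate | CC(C)(Cl)C(=O)CC/C(C[Si](C)(C)C)=C/CC/C(C)=C/COC(C)=O
F3 | step 6 | (2E,6Z,10R)-11-chloro-10-hydroxy-3,11-dimethyl-7-[(trimethylsilyl)methyl]dodeca-2,6-dien-1-yl acetate | CC(C)(Cl)[C@H](O)CC/C(C[Si](C)(C)C)=C/CC/C(C)=C/COC(C)=O
F4 | step 6 | (2E,6Z)-9-[(2R)-3,3-dimethyloxiran-2-yl]-3-methyl-7-[(trimethylsilyl)methyl]nona-2,6-dien-1-ol | CC1(C)O[C@@H]1CC/C(C[Si](C)(C)C)=C/CC/C(C)=C/CO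
F5 | step 7 | rac-(2E)-5-[(1S,3R)-3-hydroxy-2,2-dimethyl-6-methylidenecyclohexyl]-3-methylpent-2-en-1-yl acetate (racemate, one enantiomer drawn) | C=C1CC[C@@H](O)C(C)(C)[C@H]1CC/C(C)=C/COC(C)=O
F6 | step 7 | (1R,3S)-3-[(3E)-5-(acetyloxy)-3-methylpent-3-en-1-yl]-2,2-dimethyl-4-methylidenecyclohexyl (2S)-methoxy(phenyl)acetate | C=C1CC[C@@H](OC(=O)[C@@H](OC)c2ccccc2)C(C)(C)[C@H]1CC/C(C)=C/COC(C)=O
F7 | step 5 | (2E)-6-hydroxy-3-methylhex-2-en-1-yl acetate | OCCC/C(C)=C/COC(C)=O
F8 | step 5 | (2E)-6-iodo-3-methylhex-2-en-1-yl acetate | ICCC/C(C)=C/COC(C)=O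
F9 | step 5 | [(4E)-6-(acetyloxy)-4-methylhex-4-en-1-yl]triphenylphosphonium iodide | c1ccc(cc1)[P+](c1ccccc1)(c1ccccc1)CCC/C(C)=C/COC(C)=O.[I-]
F10 | step 5 | (2E)-6-(2,2-dimethyl-1,3-dioxan-5-ylidene)-3-methylhex-2-en-1-yl acetate | CC1(C)OCC(=CCC/C(C)=C/COC(C)=O)CO1
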